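**Retrosynthetic overview**
1. Ring D is closed last. The O–C2 bond of the hydroxychroman comes from 6-endo opening of an (R)-prenyl epoxide by the 4'-OH of an epoxy-kaempferol. One global hydrogenolysis frees that phenol, and the C–O bond at the stereocentre is never broken.
2. Ring C (the O1–C2 bond and the 3-OH) comes from alkaline-peroxide oxidative cyclisation of a 2'-hydroxychalcone (chalcone → dihydroflavonol → flavonol). The (R)-epoxide is installed on the complete prenylated chalcone in the same flask with a fructose-derived dioxirane.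
3. The chalcone comes from a Claisen–Schmidt union of di-O-benzyl phloroacetophenone (ring A) and 4-benzyloxy-3-prenylbenzaldehyde (ring B).
4. The ring B piece comes from ortho C-prenylation of 4-hydroxybenzaldehyde. This precedes the union because on a finished flavonol C6/C8 of ring A would be prenylated first.
5. Ring order: A and B are bought, then C is formed, then D.

Assumption: the [C@H] centre of the given SMILES is read as (3R) in chroman numbering, and Oxone is treated as its active salt KHSO5.

**Route**

Step 1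
Reactants: 1 4-hydroxybenzaldehyde; 2 prenyl bromide (1-bromo-3-methylbut-2-ene)
Product: 3 4-hydroxy-3-(3-methylbut-2-en-1-yl)benzaldehyde
Conditions: KOH (1.1 equiv), H2O, 0 °C → rt, 24 h
Reagents that add atoms: none
Why: Ortho C-alkylation of a phenoxide (the chemical counterpart of aromatic prenyl transfer): in water the phenoxide oxygen is heavily solvated, so part of the SN2 attack on the soft allylic bromide comes from the ortho carbon and tautomerisation restores the phenol, the neutral O-prenyl ether being removed by base extraction, and no stereocentre is formed.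

Step 2
Reactants: 3 4-hydroxy-3-(3-methylbut-2-en-1-yl)benzaldehyde
Product: 4 4-(benzyloxy)-3-(3-methylbut-2-en-1-yl)benzaldehyde
Conditions: BnBr (1.1 equiv), K2CO3 (1.5 equiv), DMF, rt, 6 h
Reagents that add atoms: benzyl bromide, BrCc1ccccc1
Why: Williamson ether synthesis on the acidic para-formyl phenol, needed because a free 4-phenoxide would deactivate the chalcone towards HOO- in step 5 and would open the later epoxide in the 5-exo sense under base.

Step 3
Reactants: 5 2',4',6'-trihydroxyacetophenone (phloroacetophenone)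
Product: 6 1-[2,4-bis(benzyloxy)-6-hydroxyphenyl]ethan-1-one
Conditions: BnBr (2.05 equiv), K2CO3 (2.2 equiv), DMF, 0 °C → rt, 12 h
Reagents that add atoms: benzyl bromide, BrCc1ccccc1
Why: Williamson ether synthesis that stops after two benzylations because the remaining ortho OH is held in a strong hydrogen bond to the acetyl C=O, and this OH is kept free as the ring C nucleophile.

Step 4
Reactants: 4 4-(benzyloxy)-3-(3-methylbut-2-en-1-yl)benzaldehyde; 6 1-[2,4-bis(benzyloxy)-6-hydroxyphenyl]ethan-1-one
Product: 7 (E)-1-[2,4-bis(benzyloxy)-6-hydroxyphenyl]-3-[4-(benzyloxy)-3-(3-methylbut-2-en-1-yl)phenyl]prop-2-en-1-one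
Conditions: KOH (50% aq, 10 equiv), EtOH–THF, rt, 48 h
Reagents that add atoms: none
Why: Claisen–Schmidt (crossed aldol) condensation, in which the non-enolisable aldehyde accepts the ketone enolate and E1cB loss of water gives the thermodynamic (E)-enone.

Step 5
Reactants: 7 (E)-1-[2,4-bis(benzyloxy)-6-hydroxyphenyl]-3-[4-(benzyloxy)-3-(3-methylbut-2-en-1-yl)phenyl]prop-2-en-1-one
Product: 10 5,7-bis(benzyloxy)-2-(4-(benzyloxy)-3-{[(2R)-3,3-dimethyloxiran-2-yl]methyl}phenyl)-3-hydroxy-4H-chromen-4-one, via epoxychalcone 8 (not isolated), via trans-dihydroflavonol 9 (not isolated)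
Conditions: D-fructose-derived Shi ketone (1,2:4,5-di-O-isopropylidene-β-D-erythro-2,3-hexodiulo-2,6-pyranose, 0.3 equiv), KHSO5 (1.4 equiv, as 2KHSO5·KHSO4·K2SO4), K2CO3, Bu4NHSO4 (cat.), Na2B4O7 buffer pH 10.5, DME–DMM (nitrile-free), −5 °C, 2 h; then MeOH, 5 M NaOH, 30% H2O2, 0 °C → rt, 12 h; work-up at pH 7
Reagents that add atoms: potassium peroxymonosulfate KHSO5, [K+].[O-]S(=O)(=O)OO (epoxide oxygen, passed on through the dioxirane); hydrogen peroxide, OO (oxygen of the 3-OH)
Why: Proposed new method: an electrophilic and a nucleophilic oxygen transfer are run one after the other in one flask because they cannot cross over - the dioxirane made from the D-fructose-derived ketone and KHSO5 epoxidises only the electron-rich trisubstituted prenyl alkene through the spiro transition state that delivers oxygen to the face giving the (R)-epoxide (about 90% ee expected; the enone is electron-poor, the 2'-OH is hydrogen-bonded on an acyl-deactivated ring, and any enone epoxide formed lies on the productive path), then HOO- adds to the enone, the 2'-phenoxide closes ring C at the para-benzyloxy-stabilised β-carbon to dihydroflavonol 9 and further H2O2/NaOH dehydrogenates 9 to the flavonol, while the hindered trialkyl epoxide, whose neighbouring phenol is still benzylated, is inert to base; the closest known reactions are the Shi asymmetric epoxidation and the Algar–Flynn–Oyamada reaction, each known as a separate operation.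

Step 6
Reactants: 10 5,7-bis(benzyloxy)-2-(4-(benzyloxy)-3-{[(2R)-3,3-dimethyloxiran-2-yl]methyl}phenyl)-3-hydroxy-4H-chromen-4-one
Product: 12 3,5,7-trihydroxy-2-[(3R)-3-hydroxy-2,2-dimethyl-3,4-dihydro-2H-chromen-6-yl]-4H-chromen-4-one, via debenzylated epoxyflavonol 11 (not isolated)
Conditions: H2 (1 atm), 10% Pd/C, EtOAc–THF, rt; filter under Ar; then HFIP, camphorsulfonic acid (10 mol%), 0 °C, high dilution
Reagents that add atoms: none
Why: Hydrogenolysis removes the three benzyl ethers without touching the non-benzylic epoxide or the flavonol, and the freed 4'-OH then opens the acid-activated epoxide at its tertiary carbon (biomimetic 6-endo-tet, Markovnikov, SN1-like opening favoured by ionising, non-nucleophilic HFIP), so ring D closes while the C–O bond at the stereocentre stays intact and (R) is carried over unchanged.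

**Compound list**
1 | 4-hydroxybenzaldehyde | O=Cc1ccc(O)cc1 | starting material
2 | prenyl bromide (1-bromo-3-methylbut-2-ene) | CC(C)=CCBr | starting material
3 | 4-hydroxy-3-(3-methylbut-2-en-1-yl)benzaldehyde | CC(C)=CCc1cc(C=O)ccc1O | intermediate
4 | 4-(benzyloxy)-3-(3-methylbut-2-en-1-yl)benzaldehyde | CC(C)=CCc1cc(C=O)ccc1OCc1ccccc1 | intermediate
5 | 2',4',6'-trihydroxyacetophenone | CC(=O)c1c(O)cc(O)cc1O | starting material
6 | 1-[2,4-bis(benzyloxy)-6-hydroxyphenyl]ethan-1-one | CC(=O)c1c(O)cc(OCc2ccccc2)cc1OCc1ccccc1 | intermediate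
7 | (E)-1-[2,4-bis(benzyloxy)-6-hydroxyphenyl]-3-[4-(benzyloxy)-3-(3-methylbut-2-en-1-yl)phenyl]prop-2-en-1-one | CC(C)=CCc1cc(/C=C/C(=O)c2c(O)cc(OCc3ccccc3)cc2OCc2ccccc2)ccc1OCc1ccccc1 | intermediate
8 | (E)-1-[2,4-bis(benzyloxy)-6-hydroxyphenyl]-3-(4-(benzyloxy)-3-{[(2R)-3,3-dimethyloxiran-2-yl]methyl}phenyl)prop-2-en-1-one | CC1(C)O[C@@H]1Cc1cc(/C=C/C(=O)c2c(O)cc(OCc3ccccc3)cc2OCc2ccccc2)ccc1OCc1ccccc1 | intermediate (not isolated)
9 | trans-5,7-bis(benzyloxy)-2-(4-(benzyloxy)-3-{[(2R)-3,3-dimethyloxiran-2-yl]methyl}phenyl)-3-hydroxychroman-4-one (both trans diastereomers; C2/C3 left open in the SMILES and lost in the next event) | CC1(C)O[C@@H]1Cc1cc(C2Oc3cc(OCc4ccccc4)cc(OCc4ccccc4)c3C(=O)C2O)ccc1OCc1ccccc1 | intermediate (not isolated)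
10 | 5,7-bis(benzyloxy)-2-(4-(benzyloxy)-3-{[(2R)-3,3-dimethyloxiran-2-yl]methyl}phenyl)-3-hydroxy-4H-chromen-4-one | CC1(C)O[C@@H]1Cc1cc(-c2oc3cc(OCc4ccccc4)cc(OCc4ccccc4)c3c(=O)c2O)ccc1OCc1ccccc1 | intermediate
11 | 2-(3-{[(2R)-3,3-dimethyloxiran-2-yl]methyl}-4-hydroxyphenyl)-3,5,7-trihydroxy-4H-chromen-4-one | CC1(C)O[C@@H]1Cc1cc(-c2oc3cc(O)cc(O)c3c(=O)c2O)ccc1O | intermediate (not isolated)
12 | 3,5,7-trihydroxy-2-[(3R)-3-hydroxy-2,2-dimethyl-3,4-dihydro-2H-chromen-6-yl]-4H-chromen-4-one | CC1(C)Oc2ccc(-c3oc4cc(O)cc(O)c4c(=O)c3O)cc2C[C@H]1O | target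

**Count**
Total steps: 6. Longest linear sequence: 5 (steps 1, 2, 4, 5, 6).

**Three steps most likely to fail**

Step 5 is the riskiest. The dioxirane may attack the phenolic ring A of the chalcone. Chalcones with a 6'-alkoxy group are also known to divert to aurones under alkaline peroxide.

The fallback sets out from 7 and comes back at 10. It avoids both the free phenol and the peroxide cyclisation.
- Catalytic I2 in DMSO at 120 °C closes ring C first (oxa-Michael addition, then iodination and elimination) to give the prenylflavone tribenzyl ether F1.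
- A standard Shi epoxidation of this phenol-free substrate gives the (R)-epoxyflavone F2.
- Dimethyldioxirane in acetone–CH2Cl2 at 0 °C then oxidises the C2=C3 bond to the labile flavone 2,3-oxide F3, which isomerises on silica gel to 10.

Step 6 comes next. The freed phenol may attack the secondary epoxide carbon (5-exo, giving a dihydrobenzofuran with a hydroxyisopropyl group). The epoxide may instead rearrange to the ketone by hydride shift.

The fallback sets out from 10 and comes back at 12. It replaces epoxide opening by a cyclodehydration in which only a six-membered ring can form.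
- Dilute HClO4 in THF–H2O adds water at the tertiary carbon while the phenol is still benzylated, giving the (R)-diol tribenzyl ether F4.
- H2 over Pd/C gives the free (R)-diol flavonol F5.
- TsOH·H2O in HFIP at 40 °C ionises only the tertiary alcohol. The 4'-OH traps that cation, and the non-activated secondary carbinol keeps its configuration, so 12 results.

Step 1 is third. O-prenylation and double alkylation compete, so a yield of only 30–40% is expected.

The fallback sets out from 1 and comes back at 4, so it also replaces step 2.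
- Br2 in CHCl3–MeOH at 0 °C gives 3-bromo-4-hydroxybenzaldehyde F6.
- BnBr and K2CO3 in DMF give 4-(benzyloxy)-3-bromobenzaldehyde F7.
- Stille coupling with tributyl(3-methylbut-2-en-1-yl)stannane and Pd(PPh3)4 in DMF at 90 °C installs the linear prenyl group and gives 4.

**Further compounds**
F1 | step 5 | 5,7-bis(benzyloxy)-2-[4-(benzyloxy)-3-(3-methylbut-2-en-1-yl)phenyl]-4H-chromen-4-one | CC(C)=CCc1cc(-c2cc(=O)c3c(OCc4ccccc4)cc(OCc4ccccc4)cc3o2)ccc1OCc1ccccc1
F2 | step 5 | 5,7-bis(benzyloxy)-2-(4-(benzyloxy)-3-{[(2R)-3,3-dimethyloxiran-2-yl]methyl}phenyl)-4H-chromen-4-one | CC1(C)O[C@@H]1Cc1cc(-c2cc(=O)c3c(OCc4ccccc4)cc(OCc4ccccc4)cc3o2)ccc1OCc1ccccc1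
F3 | step 5 | 2,3-epoxide of F2 (both faces of the C2=C3 bond) | CC1(C)O[C@@H]1Cc1cc(C23Oc4cc(OCc5ccccc5)cc(OCc5ccccc5)c4C(=O)C2O3)ccc1OCc1ccccc1
F4 | step 6 | 5,7-bis(benzyloxy)-2-{4-(benzyloxy)-3-[(2R)-2,3-dihydroxy-3-methylbutyl]phenyl}-3-hydroxy-4H-chromen-4-one | CC(C)(O)[C@H](O)Cc1cc(-c2oc3cc(OCc4ccccc4)cc(OCc4ccccc4)c3c(=O)c2O)ccc1OCc1ccccc1
F5 | step 6 | 2-{3-[(2R)-2,3-dihydroxy-3-methylbutyl]-4-hydroxyphenyl}-3,5,7-trihydroxy-4H-chromen-4-one | CC(C)(O)[C@H](O)Cc1cc(-c2oc3cc(O)cc(O)c3c(=O)c2O)ccc1O
F6 | step 1 | 3-bromo-4-hydroxybenzaldehyde | O=Cc1ccc(O)c(Br)c1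
F7 | step 1 | 4-(benzyloxy)-3-bromobenzaldehyde | O=Cc1ccc(OCc2ccccc2)c(Br)c1
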